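**Retrosynthetic overview**
- End game: the C17 formyl group comes from an equatorial hydroxymethyl-anion addition to a C8 ketone (axial 8-OH) and a late oxidation. The C12–C16 chain with its (13Z)-enoate comes from a B-alkyl Suzuki coupling of a C9 vinyl group (C11=C12) with methyl (Z)-3-iodobut-2-enoate.
- The strategy rests on the trans C5–C10 fusion of rings A and B, with the quaternary C10 methyl (C20) next to C9, which carries C11 on the same face. This maps onto an (E)-3-methyl-2-enoate (C9=C10) linked through C1–C4 to a 1-oxygenated diene C5=C6–C7=C8. One intramolecular Diels–Alder reaction forms C5–C10 and C8–C9 and closes rings A and B together.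
- The trienoate is built from methyl geranate: cleavage of the remote alkene, reagent-controlled reverse prenylation (C3 stereocentre, C4 gem-dimethyl), then a geometry-defined (E,E)-dienyl ether by Wittig, boron-Takai and copper-mediated C–O coupling.
- The C8 oxygen is carried as a 4-methoxybenzyl (PMB) ether so that it can be released with DDQ after the enoate is in place.

Key step: step 8

Assumption: methyl geranate is used as the pure (2E)-isomer; ring compounds are discussed with labdane locants (C1–C20, C17 = formyl carbon), and axial/equatorial refer to the trans-decalin chair.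

**Step 1**
Reactants: 1 methyl (2E)-geranate
Product: 3 methyl (2E)-3-methyl-6-oxohex-2-enoate, via ozonide 2 (not isolated)
Conditions: O3 (1 equiv, Sudan Red 7B end point), CH2Cl2, −78 °C; then PPh3, −78 °C → rt
Reagents that add atoms: ozone, [O-][O+]=O
Why: Chemoselective ozonolysis with reductive work-up; electrophilic ozone attacks the electron-rich trisubstituted 6,7-alkene far faster than the ester-conjugated 2,3-alkene, whose (E)-geometry is untouched.

**Step 2**
Reactants: 3 methyl (2E)-3-methyl-6-oxohex-2-enoate; 4 3-methylbuta-1,2-diene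
Product: 7 methyl (2E,6R)-6-hydroxy-3,7,7-trimethylnona-2,8-dienoate, via prenylborane 5 (not isolated), via borinate ester 6 (not isolated)
Conditions: (−)-Ipc2BH [from (+)-α-pinene], 4, THF, −25 °C; then 3, Et2O, −78 °C; then HOCH2CH2NH2, rt
Reagents that add atoms: none
Why: Brown allylboration; the prenylborane reacts at its γ-carbon through a closed chair transition state, so the gem-dimethyl carbon bonds to the aldehyde (reverse prenylation), and the isopinocampheyl groups from (+)-α-pinene direct attack to the Si face to give the (6R)-alcohol, whose enantiomeric purity fixes that of every later compound.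

**Step 3**
Reactants: 7 methyl (2E,6R)-6-hydroxy-3,7,7-trimethylnona-2,8-dienoate
Product: 8 methyl (2E,6R)-6-[(tert-butyldimethylsilyl)oxy]-3,7,7-trimethylnona-2,8-dienoate
Conditions: TBSOTf, 2,6-lutidine, CH2Cl2, 0 °C
Reagents that add atoms: tert-butyldimethylsilyl trifluoromethanesulfonate, CC(C)(C)[Si](C)(C)OS(=O)(=O)C(F)(F)F
Why: Silylation with a silyl triflate and a hindered pyridine base protects even this neopentyl-type secondary alcohol, and nothing else in the molecule reacts.

**Step 4**
Reactants: 8 methyl (2E,6R)-6-[(tert-butyldimethylsilyl)oxy]-3,7,7-trimethylnona-2,8-dienoate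
Product: 10 methyl (2E,6R)-6-[(tert-butyldimethylsilyl)oxy]-3,7,7-trimethyl-8-oxooct-2-enoate, via diol 9 (not isolated)
Conditions: OsO4 (2 mol%), NaIO4, 2,6-lutidine, dioxane/H2O 3:1, rt
Reagents that add atoms: osmium tetroxide, O=[Os](=O)(=O)=O; sodium periodate (terminal oxidant that resupplies the oxygen), [Na+].[O-]I(=O)(=O)=O
Why: Lemieux–Johnson cleavage; OsO4 dihydroxylates the isolated vinyl group in preference to the electron-poor trisubstituted enoate, periodate cleaves the diol, and the resulting aldehyde has no α-hydrogen and cannot enolise.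

**Step 5**
Reactants: 10 methyl (2E,6R)-6-[(tert-butyldimethylsilyl)oxy]-3,7,7-trimethyl-8-oxooct-2-enoate; 11 (triphenylphosphoranylidene)acetaldehyde
Product: 12 methyl (2E,6R,8E)-6-[(tert-butyldimethylsilyl)oxy]-3,7,7-trimethyl-10-oxodeca-2,8-dienoate
Conditions: 11 (1.3 equiv), toluene, 90 °C
Reagents that add atoms: none
Why: Wittig reaction with a stabilised formyl ylide is (E)-selective, and the conjugated product is a poorer electrophile for this weakly nucleophilic ylide, which limits a second homologation.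

**Step 6**
Reactants: 12 methyl (2E,6R,8E)-6-[(tert-butyldimethylsilyl)oxy]-3,7,7-trimethyl-10-oxodeca-2,8-dienoate
Product: 13 methyl (2E,6R,8E,10E)-6-[(tert-butyldimethylsilyl)oxy]-3,7,7-trimethyl-11-(4,4,5,5-tetramethyl-1,3,2-dioxaborolan-2-yl)undeca-2,8,10-trienoate
Conditions: Cl2CHBpin, CrCl2, LiI, THF, rt
Reagents that add atoms: 2-(dichloromethyl)-4,4,5,5-tetramethyl-1,3,2-dioxaborolane, ClC(Cl)B1OC(C)(C)C(C)(C)O1
Why: Takai–Utimoto olefination; the gem-dichromium species made from the dichloromethylboronate adds to the aldehyde and eliminates to place boron trans (10E), while divalent chromium leaves the ester, the silyl ether and the existing alkenes alone.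

**Step 7**
Reactants: 13 dienyl pinacol boronate (as above); 14 4-methoxybenzyl alcohol
Product: 15 methyl (2E,6R,8E,10E)-6-[(tert-butyldimethylsilyl)oxy]-11-[(4-methoxybenzyl)oxy]-3,7,7-trimethylundeca-2,8,10-trienoate
Conditions: Cu(OAc)2 (2 equiv), Et3N, 14 (excess, co-solvent), CH2Cl2, 4 Å sieves, air, rt
Reagents that add atoms: none
Why: Chan–Lam-type copper-promoted etherification of an alkenyl boronate; transmetallation to copper, oxidation to trivalent copper and C–O reductive elimination retain the alkene geometry, so the (10E)-enol ether results, and the amine-buffered room-temperature conditions spare the methyl ester.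

**Step 8**
Reactants: 15 methyl (2E,6R,8E,10E)-6-[(tert-butyldimethylsilyl)oxy]-11-[(4-methoxybenzyl)oxy]-3,7,7-trimethylundeca-2,8,10-trienoate
Product: 16 methyl (1S,2R,4aS,6R,8aR)-6-[(tert-butyldimethylsilyl)oxy]-2-[(4-methoxybenzyl)oxy]-5,5,8a-trimethyl-1,2,4a,5,6,7,8,8a-octahydronaphthalene-1-carboxylate (labdane locants: 3-OTBS, 8-OPMB, 6-ene, C11 ester)
Conditions: toluene (0.01 M, degassed), BHT, base-washed sealed tube, 185 °C
Reagents that add atoms: none
Why: Concerted, asynchronous, suprafacial [4+2] cycloaddition in which the unoxygenated diene terminus C5 bonds to the enoate β-carbon C10 and the oxygenated terminus C8 bonds to C9, the polarity match of a 1-alkoxydiene with an acrylate-type dienophile; the closest known reaction type is the thermal type 1 intramolecular Diels–Alder reaction of 1,7,9-decatrienoates with a trisubstituted dienophile. Ring B closes as the cyclohexene of the cycloaddition, and ring A closes as the six-membered ring spanned by the four-carbon tether C1–C4 (fused mode) in a chair. C9 and C10 follow from the (E)-enoate geometry (methyl and ester cis, carried over suprafacially), C5 (trans fusion) and C8 follow from the ester-endo, tether-anti transition state of the (E,E)-diene, and the absolute sense of all four is set by C3, whose silyloxy group takes the equatorial site of the chair tether. The step needs endo over exo selectivity and π-facial selectivity: the first rests on the chair tether, where only the anti arrangement keeps both the diene arm and the enoate arm equatorial, and on the endo preference of the ester; the second rests only on the equatorial preference of the C3 substituent, so the cis-fused and C3-axial adducts are expected as minor, chromatographically separable diastereomers. The C8 configuration (PMB ether cis to the ester) is of no consequence because C8 later becomes a ketone.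

**Step 9**
Reactants: 16 cycloadduct (as above)
Product: 17 methyl (1S,2R,4aS,6R,8aR)-6-[(tert-butyldimethylsilyl)oxy]-2-[(4-methoxybenzyl)oxy]-5,5,8a-trimethyldecahydronaphthalene-1-carboxylate
Conditions: [Ir(cod)(PCy3)(py)]PF6 (5 mol%), H2 (1 atm), CH2Cl2, rt
Reagents that add atoms: none
Why: Homogeneous iridium-catalysed hydrogenation saturates the cis-disubstituted C6=C7 alkene without the hydrogenolysis of the allylic PMB ether that heterogeneous palladium would cause; no stereocentre is formed.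

**Step 10**
Reactants: 17 saturated ester (as above)
Product: 18 [(1R,2R,4aS,6R,8aR)-6-[(tert-butyldimethylsilyl)oxy]-2-[(4-methoxybenzyl)oxy]-5,5,8a-trimethyldecahydronaphthalen-1-yl]methanol
Conditions: LiAlH4, THF, 0 °C → rt; aqueous work-up
Reagents that add atoms: none
Why: Hydride reduction of the hindered ester to the C11 primary alcohol; both ethers are inert (the descriptor at C9 changes only through CIP priorities).

**Step 11**
Reactants: 18 C11 alcohol (as above)
Product: 19 (1S,2R,4aS,6R,8aR)-6-[(tert-butyldimethylsilyl)oxy]-2-[(4-methoxybenzyl)oxy]-5,5,8a-trimethyldecahydronaphthalene-1-carbaldehyde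
Conditions: Dess–Martin periodinane, NaHCO3, CH2Cl2, 0 °C → rt
Reagents that add atoms: none
Why: Dess–Martin oxidation under buffered, non-basic conditions gives the β-alkoxy aldehyde without elimination, and the formyl group stays equatorial.

**Step 12**
Reactants: 19 C11 aldehyde (as above)
Product: 20 (1S,2R,4aS,6R,8aR)-1-ethenyl-6-[(tert-butyldimethylsilyl)oxy]-2-[(4-methoxybenzyl)oxy]-5,5,8a-trimethyldecahydronaphthalene (numbered as in 19)
Conditions: Ph3PCH3Br, KN(SiMe3)2, THF, 0 °C; then 19, −78 → 0 °C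
Reagents that add atoms: methylenetriphenylphosphorane (from methyltriphenylphosphonium bromide), C=P(c1ccccc1)(c1ccccc1)c1ccccc1
Why: Wittig methylenation; the small, very reactive ylide adds to the hindered aldehyde at low temperature faster than it enolises it, so β-elimination of the trans-diaxial PMB ether is avoided.

**Step 13**
Reactants: 20 C9-vinyl compound (as above); 21 methyl (2Z)-3-iodobut-2-enoate
Product: 23 methyl (2Z)-5-[(1S,2R,4aS,6R,8aR)-6-[(tert-butyldimethylsilyl)oxy]-2-[(4-methoxybenzyl)oxy]-5,5,8a-trimethyldecahydronaphthalen-1-yl]-3-methylpent-2-enoate, via alkylborane 22 (not isolated)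
Conditions: 9-BBN, THF, rt; then 21, PdCl2(dppf) (5 mol%), AsPh3, 3 M aq. K3PO4, DMF, rt
Reagents that add atoms: none
Why: Anti-Markovnikov hydroboration of the only alkene followed by B-alkyl Suzuki–Miyaura coupling, which retains the geometry of the (Z)-β-iodoenoate, so the chain ends cis to the ester (13Z), a geometry that olefination of a methyl ketone would not give reliably.

**Step 14**
Reactants: 23 PMB ether enoate (as above)
Product: 24 methyl (2Z)-5-[(1S,2R,4aS,6R,8aR)-6-[(tert-butyldimethylsilyl)oxy]-2-hydroxy-5,5,8a-trimethyldecahydronaphthalen-1-yl]-3-methylpent-2-enoate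
Conditions: DDQ, CH2Cl2/pH 7 buffer, 0 °C → rt
Reagents that add atoms: none
Why: Oxidative cleavage of the electron-rich PMB ether by DDQ; the enoate and the silyl ether are inert to it.

**Step 15**
Reactants: 24 C8 alcohol (as above)
Product: 25 methyl (2Z)-5-[(1S,4aS,6R,8aR)-6-[(tert-butyldimethylsilyl)oxy]-5,5,8a-trimethyl-2-oxodecahydronaphthalen-1-yl]-3-methylpent-2-enoate
Conditions: Dess–Martin periodinane, NaHCO3, CH2Cl2, rt
Reagents that add atoms: none
Why: Dess–Martin oxidation of the axial secondary alcohol to the C8 ketone; C9 already holds its chain equatorial, the preferred configuration next to the ketone.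

**Step 16**
Reactants: 25 C8 ketone (as above)
Product: 26 methyl (2Z)-5-[(1S,2R,4aS,6R,8aR)-6-[(tert-butyldimethylsilyl)oxy]-2-{[dimethyl(propan-2-yloxy)silyl]methyl}-2-hydroxy-5,5,8a-trimethyldecahydronaphthalen-1-yl]-3-methylpent-2-enoate
Conditions: (i-PrO)Me2SiCH2MgCl [from (i-PrO)Me2SiCH2Cl, Mg, THF], THF, 0 °C → rt; aq. NH4Cl
Reagents that add atoms: (isopropoxydimethylsilyl)methylmagnesium chloride, CC(C)O[Si](C)(C)C[Mg]Cl
Why: Grignard addition of a hydroxymethyl-anion equivalent; the axial approach to C8 is blocked by the 1,3-diaxial C10 methyl, so the nucleophile enters equatorially and the hydroxyl ends axial (8R) as the target requires, while the β,β-disubstituted enoate is far less electrophilic than the ketone.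

**Step 17**
Reactants: 26 β-hydroxysilane (as above)
Product: 27 methyl (2Z)-5-[(1S,2R,4aS,6R,8aR)-6-[(tert-butyldimethylsilyl)oxy]-2-hydroxy-2-(hydroxymethyl)-5,5,8a-trimethyldecahydronaphthalen-1-yl]-3-methylpent-2-enoate
Conditions: KF, KHCO3, 30% H2O2, THF/MeOH, rt
Reagents that add atoms: hydrogen peroxide, OO
Why: Tamao–Fleming oxidation turns the C17–Si bond into C17–OH under weakly basic conditions that neither epoxidise the β,β-disubstituted enoate nor cleave the hindered TBS ether.

**Step 18**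
Reactants: 27 diol ester (as above)
Product: 28 (2Z)-5-[(1S,2R,4aS,6R,8aR)-6-[(tert-butyldimethylsilyl)oxy]-2-hydroxy-2-(hydroxymethyl)-5,5,8a-trimethyldecahydronaphthalen-1-yl]-3-methylpent-2-enoic acid
Conditions: LiOH·H2O, THF/MeOH/H2O, rt → 40 °C; then 1 M HCl to pH 3
Reagents that add atoms: lithium hydroxide, [Li+].[OH-]
Why: Saponification is done at the diol stage, before the base-sensitive α-hydroxy aldehyde exists, and the (Z)-geometry is kept because ester hydrolysis is faster than γ-deprotonation and the carboxylate is inert.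

**Step 19**
Reactants: 28 diol acid (as above)
Product: 29 (2Z)-5-[(1S,2R,4aS,6R,8aR)-6-[(tert-butyldimethylsilyl)oxy]-2-formyl-2-hydroxy-5,5,8a-trimethyldecahydronaphthalen-1-yl]-3-methylpent-2-enoic acid
Conditions: IBX, DMSO, rt
Reagents that add atoms: none
Why: IBX oxidises the primary alcohol of a 1,2-diol to the aldehyde without C–C cleavage; the tertiary C8 hydroxyl cannot be oxidised and C3 is still silylated.

**Step 20**
Reactants: 29 silylated hydroxy aldehyde acid (as above)
Product: 30 (2Z)-5-[(1S,2R,4aS,6R,8aR)-2-formyl-2,6-dihydroxy-5,5,8a-trimethyldecahydronaphthalen-1-yl]-3-methylpent-2-enoic acid (target, CNP0273710.1)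
Conditions: 48% aq. HF, MeCN, 0 °C → rt
Reagents that add atoms: none
Why: Acidic fluoride desilylation removes the hindered secondary TBS ether; the tertiary C8 alcohol does not ionise next to the formyl group, and no base is present to trigger an α-ketol rearrangement.

**Compound list**
1 | methyl (2E)-3,7-dimethylocta-2,6-dienoate (methyl geranate) | CC(C)=CCC/C(C)=C/C(=O)OC | starting material
2 | methyl (2E)-5-(5,5-dimethyl-1,2,4-trioxolan-3-yl)-3-methylpent-2-enoate (ozonide) | COC(=O)/C=C(\C)CCC1OOC(C)(C)O1 | intermediate (not isolated)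
3 | methyl (2E)-3-methyl-6-oxohex-2-enoate | COC(=O)/C=C(\C)CCC=O | intermediate
4 | 3-methylbuta-1,2-diene | CC(C)=C=C | starting material
5 | B-(3-methylbut-2-enyl)diisopinocampheylborane from (+)-α-pinene (prenylborane) | CC(C)=CCB([C@@H]1C[C@@H]2C[C@@H](C2(C)C)[C@H]1C)[C@@H]1C[C@@H]2C[C@@H](C2(C)C)[C@H]1C | intermediate (not isolated)
6 | diisopinocampheylborinate ester of alcohol 7 | COC(=O)/C=C(\C)CC[C@@H](OB([C@@H]1C[C@@H]2C[C@@H](C2(C)C)[C@H]1C)[C@@H]1C[C@@H]2C[C@@H](C2(C)C)[C@H]1C)C(C)(C)C=C | intermediate (not isolated)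
7 | methyl (2E,6R)-6-hydroxy-3,7,7-trimethylnona-2,8-dienoate | COC(=O)/C=C(\C)CC[C@@H](O)C(C)(C)C=C | intermediate
8 | methyl (2E,6R)-6-[(tert-butyldimethylsilyl)oxy]-3,7,7-trimethylnona-2,8-dienoate | COC(=O)/C=C(\C)CC[C@@H](O[Si](C)(C)C(C)(C)C)C(C)(C)C=C | intermediate
9 | methyl (2E,6R)-6-[(tert-butyldimethylsilyl)oxy]-8,9-dihydroxy-3,7,7-trimethylnon-2-enoate (both C8 epimers) | COC(=O)/C=C(\C)CC[C@@H](O[Si](C)(C)C(C)(C)C)C(C)(C)C(O)CO | intermediate (not isolated)
10 | methyl (2E,6R)-6-[(tert-butyldimethylsilyl)oxy]-3,7,7-trimethyl-8-oxooct-2-enoate | COC(=O)/C=C(\C)CC[C@@H](O[Si](C)(C)C(C)(C)C)C(C)(C)C=O | intermediate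
11 | (triphenylphosphoranylidene)acetaldehyde | O=CC=P(c1ccccc1)(c1ccccc1)c1ccccc1 | starting material
12 | methyl (2E,6R,8E)-6-[(tert-butyldimethylsilyl)oxy]-3,7,7-trimethyl-10-oxodeca-2,8-dienoate | COC(=O)/C=C(\C)CC[C@@H](O[Si](C)(C)C(C)(C)C)C(C)(C)/C=C/C=O | intermediate
13 | methyl (2E,6R,8E,10E)-6-[(tert-butyldimethylsilyl)oxy]-3,7,7-trimethyl-11-(4,4,5,5-tetramethyl-1,3,2-dioxaborolan-2-yl)undeca-2,8,10-trienoate | COC(=O)/C=C(\C)CC[C@@H](O[Si](C)(C)C(C)(C)C)C(C)(C)/C=C/C=C/B1OC(C)(C)C(C)(C)O1 | intermediate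
14 | 4-methoxybenzyl alcohol | COc1ccc(CO)cc1 | starting material
15 | methyl (2E,6R,8E,10E)-6-[(tert-butyldimethylsilyl)oxy]-11-[(4-methoxybenzyl)oxy]-3,7,7-trimethylundeca-2,8,10-trienoate | COC(=O)/C=C(\C)CC[C@@H](O[Si](C)(C)C(C)(C)C)C(C)(C)/C=C/C=C/OCc1ccc(OC)cc1 | intermediate
16 | methyl (1S,2R,4aS,6R,8aR)-6-[(tert-butyldimethylsilyl)oxy]-2-[(4-methoxybenzyl)oxy]-5,5,8a-trimethyl-1,2,4a,5,6,7,8,8a-octahydronaphthalene-1-carboxylate | COC(=O)[C@H]1[C@]2(C)CC[C@@H](O[Si](C)(C)C(C)(C)C)C(C)(C)[C@H]2C=C[C@H]1OCc1ccc(OC)cc1 | intermediate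
17 | methyl (1S,2R,4aS,6R,8aR)-6-[(tert-butyldimethylsilyl)oxy]-2-[(4-methoxybenzyl)oxy]-5,5,8a-trimethyldecahydronaphthalene-1-carboxylate | COC(=O)[C@H]1[C@]2(C)CC[C@@H](O[Si](C)(C)C(C)(C)C)C(C)(C)[C@H]2CC[C@H]1OCc1ccc(OC)cc1 | intermediate
18 | [(1R,2R,4aS,6R,8aR)-6-[(tert-butyldimethylsilyl)oxy]-2-[(4-methoxybenzyl)oxy]-5,5,8a-trimethyldecahydronaphthalen-1-yl]methanol | OC[C@H]1[C@]2(C)CC[C@@H](O[Si](C)(C)C(C)(C)C)C(C)(C)[C@H]2CC[C@H]1OCc1ccc(OC)cc1 | intermediate
19 | (1S,2R,4aS,6R,8aR)-6-[(tert-butyldimethylsilyl)oxy]-2-[(4-methoxybenzyl)oxy]-5,5,8a-trimethyldecahydronaphthalene-1-carbaldehyde | O=C[C@H]1[C@]2(C)CC[C@@H](O[Si](C)(C)C(C)(C)C)C(C)(C)[C@H]2CC[C@H]1OCc1ccc(OC)cc1 | intermediate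
20 | (1S,2R,4aS,6R,8aR)-1-ethenyl-6-[(tert-butyldimethylsilyl)oxy]-2-[(4-methoxybenzyl)oxy]-5,5,8a-trimethyldecahydronaphthalene | C=C[C@H]1[C@]2(C)CC[C@@H](O[Si](C)(C)C(C)(C)C)C(C)(C)[C@H]2CC[C@H]1OCc1ccc(OC)cc1 | intermediate
21 | methyl (2Z)-3-iodobut-2-enoate | C/C(I)=C/C(=O)OC | starting material
22 | B-alkyl-9-borabicyclo[3.3.1]nonane from 20 (boron on C12) | C1CC2CCCC(C1)B2CC[C@H]1[C@]2(C)CC[C@@H](O[Si](C)(C)C(C)(C)C)C(C)(C)[C@H]2CC[C@H]1OCc1ccc(OC)cc1 | intermediate (not isolated)
23 | methyl (2Z)-5-[(1S,2R,4aS,6R,8aR)-6-[(tert-butyldimethylsilyl)oxy]-2-[(4-methoxybenzyl)oxy]-5,5,8a-trimethyldecahydronaphthalen-1-yl]-3-methylpent-2-enoate | COC(=O)/C=C(/C)CC[C@H]1[C@]2(C)CC[C@@H](O[Si](C)(C)C(C)(C)C)C(C)(C)[C@H]2CC[C@H]1OCc1ccc(OC)cc1 | intermediate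
24 | methyl (2Z)-5-[(1S,2R,4aS,6R,8aR)-6-[(tert-butyldimethylsilyl)oxy]-2-hydroxy-5,5,8a-trimethyldecahydronaphthalen-1-yl]-3-methylpent-2-enoate | COC(=O)/C=C(/C)CC[C@H]1[C@]2(C)CC[C@@H](O[Si](C)(C)C(C)(C)C)C(C)(C)[C@H]2CC[C@H]1O | intermediate
25 | methyl (2Z)-5-[(1S,4aS,6R,8aR)-6-[(tert-butyldimethylsilyl)oxy]-5,5,8a-trimethyl-2-oxodecahydronaphthalen-1-yl]-3-methylpent-2-enoate | COC(=O)/C=C(/C)CC[C@H]1[C@]2(C)CC[C@@H](O[Si](C)(C)C(C)(C)C)C(C)(C)[C@H]2CCC1=O | intermediate
26 | methyl (2Z)-5-[(1S,2R,4aS,6R,8aR)-6-[(tert-butyldimethylsilyl)oxy]-2-{[dimethyl(propan-2-yloxy)silyl]methyl}-2-hydroxy-5,5,8a-trimethyldecahydronaphthalen-1-yl]-3-methylpent-2-enoate | COC(=O)/C=C(/C)CC[C@H]1[C@]2(C)CC[C@@H](O[Si](C)(C)C(C)(C)C)C(C)(C)[C@H]2CC[C@]1(O)C[Si](C)(C)OC(C)C | intermediate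
27 | methyl (2Z)-5-[(1S,2R,4aS,6R,8aR)-6-[(tert-butyldimethylsilyl)oxy]-2-hydroxy-2-(hydroxymethyl)-5,5,8a-trimethyldecahydronaphthalen-1-yl]-3-methylpent-2-enoate | COC(=O)/C=C(/C)CC[C@H]1[C@]2(C)CC[C@@H](O[Si](C)(C)C(C)(C)C)C(C)(C)[C@H]2CC[C@]1(O)CO | intermediate
28 | (2Z)-5-[(1S,2R,4aS,6R,8aR)-6-[(tert-butyldimethylsilyl)oxy]-2-hydroxy-2-(hydroxymethyl)-5,5,8a-trimethyldecahydronaphthalen-1-yl]-3-methylpent-2-enoic acid | OC(=O)/C=C(/C)CC[C@H]1[C@]2(C)CC[C@@H](O[Si](C)(C)C(C)(C)C)C(C)(C)[C@H]2CC[C@]1(O)CO | intermediate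
29 | (2Z)-5-[(1S,2R,4aS,6R,8aR)-6-[(tert-butyldimethylsilyl)oxy]-2-formyl-2-hydroxy-5,5,8a-trimethyldecahydronaphthalen-1-yl]-3-methylpent-2-enoic acid | OC(=O)/C=C(/C)CC[C@H]1[C@]2(C)CC[C@@H](O[Si](C)(C)C(C)(C)C)C(C)(C)[C@H]2CC[C@]1(O)C=O | intermediate
30 | (2Z)-5-[(1S,2R,4aS,6R,8aR)-2-formyl-2,6-dihydroxy-5,5,8a-trimethyldecahydronaphthalen-1-yl]-3-methylpent-2-enoic acid | C/C(=C/C(=O)O)CC[C@H]1[C@]2(C)CC[C@@H](O)C(C)(C)[C@H]2CC[C@]1(O)C=O | target

**Step count and risks**
Total step count: 20. Longest linear sequence: 20 steps (1 → 30); all other inputs are commercial reagents.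

Steps most likely to fail:

1. Step 8 (key cycloaddition). What may go wrong: the exo (cis-fusing) mode may compete with the endo mode, the single C3 substituent may discriminate the two diene faces only weakly at 185 °C, and the dienyl ether may erode thermally before the sluggish trisubstituted enoate reacts. The fallback sets out from 15 and returns at 19; it changes the dienophile from ester to aldehyde so that the same two bonds form at much lower temperature. Reduction of 15 with i-Bu2AlH (CH2Cl2, −78 °C) should give (2E,6R,8E,10E)-6-[(tert-butyldimethylsilyl)oxy]-11-[(4-methoxybenzyl)oxy]-3,7,7-trimethylundeca-2,8,10-trien-1-ol F1. Oxidation with MnO2 (CH2Cl2, rt) should give (2E,6R,8E,10E)-6-[(tert-butyldimethylsilyl)oxy]-11-[(4-methoxybenzyl)oxy]-3,7,7-trimethylundeca-2,8,10-trienal F2. Cyclisation of F2 with Me2AlCl (CH2Cl2, −78 → −40 °C, or thermally near 80 °C in toluene) should give (1S,2R,4aS,6R,8aR)-6-[(tert-butyldimethylsilyl)oxy]-2-[(4-methoxybenzyl)oxy]-5,5,8a-trimethyl-1,2,4a,5,6,7,8,8a-octahydronaphthalene-1-carbaldehyde F3; the larger endo preference of the formyl group and the low temperature should sharpen both selectivities. Hydrogenation of F3 with [Ir(cod)(PCy3)(py)]PF6 and H2 then gives 19, so steps 10 and 11 fall away. The enal is kept cold because (E)-3-methyl-2-enals lose their geometry more easily than the ester, which is why the ester is the first choice.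

2. Step 7 (copper-promoted C–O coupling). What may go wrong: protodeboronation or oxidative homocoupling of the dienylboronate may outpace C–O bond formation, or the enol ether may be lost by hydrolysis on work-up. The fallback sets out from 12 and returns at 15. Takai iodo-olefination of 12 (CHI3, CrCl2, THF/dioxane, 0 °C) should give methyl (2E,6R,8E,10E)-6-[(tert-butyldimethylsilyl)oxy]-11-iodo-3,7,7-trimethylundeca-2,8,10-trienoate F4. F4 is then coupled with 14 under Ullmann-type catalysis (CuI, 3,4,7,8-tetramethyl-1,10-phenanthroline, Cs2CO3, toluene, 80 °C), a C–O coupling that also retains alkene geometry; the amount of 14 is kept small to limit ester exchange.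

3. Step 16 (C17 introduction). What may go wrong: the Grignard reagent may enolise the hindered C8 ketone instead of adding, or attack the ester during a long reaction time. The fallback sets out from 25 and returns at 28; a sulfur ylide replaces the Grignard reagent. Corey–Chaykovsky epoxidation (Me3SI, KN(SiMe3)2, THF, −10 °C) should deliver the methylene carbon equatorially for the same steric reason and give methyl (2Z)-5-[(1'S,2R,4a'S,6'R,8a'R)-6'-[(tert-butyldimethylsilyl)oxy]-5',5',8a'-trimethyloctahydro-1'H-spiro[oxirane-2,2'-naphthalen]-1'-yl]-3-methylpent-2-enoate F5, with the oxygen axial. Heating F5 with KOH in DMSO/H2O (70 °C) should open the epoxide at its primary carbon C17 and saponify the ester in the same pot, giving 28 and making steps 17 and 18 unnecessary.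

**Further compounds**
F1 | step 8 | (2E,6R,8E,10E)-6-[(tert-butyldimethylsilyl)oxy]-11-[(4-methoxybenzyl)oxy]-3,7,7-trimethylundeca-2,8,10-trien-1-ol | OC/C=C(\C)CC[C@@H](O[Si](C)(C)C(C)(C)C)C(C)(C)/C=C/C=C/OCc1ccc(OC)cc1
F2 | step 8 | (2E,6R,8E,10E)-6-[(tert-butyldimethylsilyl)oxy]-11-[(4-methoxybenzyl)oxy]-3,7,7-trimethylundeca-2,8,10-trienal | O=C/C=C(\C)CC[C@@H](O[Si](C)(C)C(C)(C)C)C(C)(C)/C=C/C=C/OCc1ccc(OC)cc1
F3 | step 8 | (1S,2R,4aS,6R,8aR)-6-[(tert-butyldimethylsilyl)oxy]-2-[(4-methoxybenzyl)oxy]-5,5,8a-trimethyl-1,2,4a,5,6,7,8,8a-octahydronaphthalene-1-carbaldehyde | O=C[C@H]1[C@]2(C)CC[C@@H](O[Si](C)(C)C(C)(C)C)C(C)(C)[C@H]2C=C[C@H]1OCc1ccc(OC)cc1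
F4 | step 7 | methyl (2E,6R,8E,10E)-6-[(tert-butyldimethylsilyl)oxy]-11-iodo-3,7,7-trimethylundeca-2,8,10-trienoate | COC(=O)/C=C(\C)CC[C@@H](O[Si](C)(C)C(C)(C)C)C(C)(C)/C=C/C=C/I
F5 | step 16 | methyl (2Z)-5-[(1'S,2R,4a'S,6'R,8a'R)-6'-[(tert-butyldimethylsilyl)oxy]-5',5',8a'-trimethyloctahydro-1'H-spiro[oxirane-2,2'-naphthalen]-1'-yl]-3-methylpent-2-enoate | COC(=O)/C=C(/C)CC[C@H]1[C@]2(C)CC[C@@H](O[Si](C)(C)C(C)(C)C)C(C)(C)[C@H]2CC[C@]13CO3
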